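## Structural features

Epimedonin L is a 2-aryl-4H-chromen-4-one. Ring A (the benzo ring, C4a to C8a) is fused to the pyranone ring C along the C4a–C8a bond, and ring B, a phenyl ring, is attached to C2 of ring C through the C2–C1′ bond. Ring A has a phloroglucinol pattern: oxygens sit on C5, C7 and C8a, the last tied into ring C as O1, and ring B carries one hydroxyl at C4′. Three 3-methylbut-2-enyl (prenyl) groups sit at C8, C3′ and C5′, each ortho to an oxygen. There is no stereocentre, so no relative configuration has to be set. The fragile parts are the three trisubstituted alkenes, which under Brønsted or strong Lewis acid take up the neighbouring phenolic oxygen (2,2-dimethylchroman formation) or HX, and the electron-rich phenols, which oxidise easily as phenolates. Ring B is symmetric and easy. The real difficulty is ring A: C6 and C8 both lie between two oxygen-bearing carbons and are hard to tell apart by electrophilic prenylation or Claisen chemistry, and the three oxygens must end in three different roles (ring oxygen, chelated 5-OH, free 7-OH). The key step uses the fact that C8 with its prenyl group lies between the oxygen-bearing carbons C8a and C7. This C8a–C8–C7 unit maps onto a ketene carbon joined to the two carbons of a prenyl-substituted ynol ether, so ring A can be built around the prenyl group with each oxygen arriving in a different form.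

## Logic of the disconnections

24 ⇒ 23 ⇒ 22. The bonds cleaved last in the forward direction are the two O–Si bonds at O7 and O4′ (23 to 24) and, before that, the O5–CH2 bond of the ethyl ether (22 to 23). The order is chosen so that every hydroxyl flanking a prenyl group is still masked while the Lewis-acidic dealkylation runs, and the final unmasking needs only buffered fluoride. The skeleton does not change, but the acid-sensitivity problem is kept out of the endgame. The demand is that the dealkylation picks the ether next to the carbonyl and spares the two silyl ethers.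

22 ⇒ 20. The O1–C2 bond of ring C is cut, which opens the pyranone to an o-hydroxyaryl ynone. In 20 only the oxygen on C8a is free, because O5 is ethylated and O7 silylated, so there is one possible ring closure. This removes ring C. The forward step must give the six-membered ring and not the five-membered one, which is why it is run through the amine adduct 21.

20 ⇒ 19 ⇒ 12 + 17. After adjusting the ketone to the alcohol 19, the C4–C3 bond is cut between the carbinol carbon and the alkyne. This splits the molecule into a ring A half and a ring B half of similar size, each three steps from purchased material. The forward demand is that the acetylide 18 adds to an aldehyde bearing a free ortho hydroxyl, and that the oxidation of 19 spares the phenol and the alkenes.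

12 ⇒ 10. The C4a–C4 bond (ring carbon to formyl carbon) is cut. 10 has one free position ortho to its hydroxyl, so an ortho-specific formylation has no choice of site. The forward step must be non-acidic because the prenyl group sits next to the free hydroxyl.

10 ⇒ 5 + 4. Three bonds are cut: C8a–C8, C7–C6 and C8a–C4a. Ring A is dissolved into a four-carbon ketene precursor and a two-carbon ynol ether that already carries the prenyl group. This is the largest simplification in the plan, a tetrasubstituted benzene with three differentiated oxygens from two small pieces, and no C6-prenyl isomer can arise. The forward demand is a single orientation of the ketene–alkyne union and tolerance of the isolated alkene to heat.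

4 ⇒ 1. The O–Si bond is cut and the alkyne is traced to an ester: the oxygen-bearing alkyne carbon is the former ester carbonyl carbon of 1, and the other alkyne carbon is a one-carbon unit inserted between it and the allylic CH2. This brings in the prenyl unit with its alkene already in place from a simple β,γ-unsaturated ester. The forward demand is that the carbenoid adds to the ester before the acidic α-hydrogens are removed, and that silylation goes to oxygen.

17 ⇒ 16 ⇒ 15 ⇒ 13. The terminal alkyne carbon is removed (back to the formyl group of 16), then the O–Si bond (to 15), then the two aryl–CH2 bonds (to 13). 13 has bromine exactly where the two prenyl groups belong and the formyl group where the alkyne must grow, so ring B needs no regiochemical decision. The forward demand is twofold transfer of the prenyl group without allylic transposition, and a silyl ether that survives basic methanol.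

## Other disconnections considered

Alternative 1: The cut is at the two benzylic bonds C3′–CH2 and C5′–CH2, made while ring B is still a saturated six-membered ketone.
- Forward key step: ethyl 4-oxocyclohexane-1-carboxylate A1, as its enamine with a cyclic secondary amine, would be alkylated by 1-bromo-3-methylbut-2-ene A2 at one α-carbon and, after the enamine re-forms on the unsubstituted side, at the other. This gives ethyl 3,5-bis(3-methylbut-2-enyl)-4-oxocyclohexane-1-carboxylate A3. Dehydrogenation would then have to give the phenol ester A4 (ethyl 4-hydroxy-3,5-bis(3-methylbut-2-enyl)benzoate).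
- In its favour: both prenyl groups arrive as intact C5 units from a cheap halide without tin or palladium, and the configuration of A3 does not matter. The 3′,5′ pattern follows from the α and α′ positions of the ketone; on this point it is the equal of the chosen plan, where 13 fixes the same pattern.
- Against it: an enamine and an allylic halide can first react at nitrogen and then rearrange with allylic transposition, which would deliver a 1,1-dimethylallyl group. Double alkylation at one carbon competes. The aromatisation must remove four hydrogens from a ring that carries two trisubstituted alkenes, and halogen, quinone and palladium hydride chemistry can all attack or shift those alkenes. A4 is still two redox adjustments and a homologation away from 17.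
- Comparison: on mechanism it is simple polar chemistry, less demanding than a pericyclic cascade. On structure it solves only ring B and leaves the C8 versus C6 problem of ring A untouched, so a step like step 2 would still be needed. On step economy it should be two to three steps longer to the same ring B alkyne.

Alternative 2: The cut is at the three C=C bonds of the prenyl groups, which are traced back to allyl groups.
- Forward key step: the triallyl triacetate A5 would be treated with 2-methylbut-2-ene A6 and the second-generation Grubbs catalyst, so that each terminal CH2 is exchanged for an isopropylidene unit. This gives Epimedonin L triacetate A7, and deacetylation would give 24.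
- In its favour: allyl groups can be placed by aromatic Claisen rearrangement of allyl ethers, which is ortho-specific and needs no tin. Allyl groups have no tertiary-cation pathway and tolerate acidic or Lewis-acidic steps, which is better than the chosen plan, where prenyl groups are carried through nine steps. The flavone core can come from textbook condensations, so step economy should be equal or better. The acetates keep phenols away from ruthenium.
- Against it: the regiochemical problem is moved, not removed, because Claisen rearrangement from O7 on a 5,7-dioxygenated ring can go to C8 or C6. Three metatheses must all run to completion; partial exchange, ethylidene transfer (crotyl groups) and ruthenium hydride isomerisation of allyl to propenyl would give congeners that are hard to separate at the last C–C-forming stage.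
- Comparison: equal or better on step count and on robustness toward acid. Weaker on positional certainty at C8, which the chosen plan secures by construction, and on the homogeneity expected from the final C–C-forming step.

Alternative 3: The cut is at C5–C6 in ring A.
- Forward key step: in the pyranone A8, the methyl ketone enolate (future C6) would attack the ester carbonyl on the pyranone (future C5) in an intramolecular Claisen condensation. Loss of methoxide and tautomerisation would give Epimedonin L 4′-methoxymethyl ether A9, and acid would give 24.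
- In its favour: the closure mirrors polyketide aromatisation. The prenyl group sits on the sp3 carbon between C8a and the C7 ketone, so its position is fixed by construction; on positional certainty it is the equal of the chosen plan. Ring A emerges directly as the free 5,7-diol, so no O5 dealkylation is needed, which is better than the chosen plan. The conditions are basic and mild toward alkenes.
- Against it: A8 is a 2,3,6-trisubstituted 4-pyranone with an ester and a branched keto side chain, and making it should be longer and less certain than making 10. Its methine hydrogen (future C8–H) is activated by both the ketone and the pyranone and is more acidic than the methyl group that must react, so a dianion or excess base is needed. 4-Pyranones can be ring-opened by alkoxide at C2 or C6. The last step needs acid on a molecule with three prenyl groups beside free hydroxyls.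
- Comparison: on mechanism it is ionic and conceptually simple; on structure it is as secure as the chosen plan for C8; on step economy and on the safety of the last step it is expected to be worse.

Key step: step 2

Assumption: 1, 5, 13, tributyl(3-methylbut-2-en-1-yl)stannane and dimethyl (1-diazo-2-oxopropyl)phosphonate are taken as purchasable, and the target, which has no stereocentre, is made exactly as drawn.

Step 1
Reactants: 1 ethyl 4-methylpent-3-enoate
Product: 4 triisopropyl[(5-methylhex-4-en-1-yn-1-yl)oxy]silane, via lithium dibromoenolate 2 (not isolated), via lithium ynolate 3 (not isolated)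
Conditions: CH2Br2, lithium 2,2,6,6-tetramethylpiperidide, THF, −78 °C; n-BuLi, −78 → 25 °C; triisopropylsilyl triflate, −78 → 0 °C
Reagents that add atoms: dibromomethane, BrCBr; triisopropylsilyl trifluoromethanesulfonate, CC(C)[Si](OS(=O)(=O)C(F)(F)F)(C(C)C)C(C)C
Why: Kowalski ester homologation stopped at the ynolate: LiCHBr2 adds to the ester, enolate 2 undergoes bromine–lithium exchange and 1,2-shift of the alkyl group to give 3, and the bulky silyl triflate silylates 3 on oxygen. Esters with comparably acidic α-hydrogens are known substrates because the weakly basic carbenoid adds faster than it deprotonates.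

Step 2
Reactants: 5 3-ethoxycyclobut-2-en-1-one; 4 triisopropyl[(5-methylhex-4-en-1-yn-1-yl)oxy]silane
Product: 10 5-ethoxy-2-(3-methylbut-2-en-1-yl)-3-[(triisopropylsilyl)oxy]phenol, via vinylketene 6 (not isolated), via vinylcyclobutenone 7 (not isolated), via dienylketene 8 (not isolated), via cyclohexadienone 9 (not isolated)
Conditions: 4 (1.3 equiv), toluene, 80 °C then 110 °C, argon
Reagents that add atoms: none
Why: This is a Danheiser benzannulation, the known thermal union of a cyclobutenone with a siloxyalkyne to a resorcinol monosilyl ether. Four-electron electrocyclic opening of 5 gives ketene 6, which is 3-ethoxybuta-1,3-dien-1-one with the ethoxy group on the inner vinyl carbon (a 1-ethoxyvinyl ketene, not a 2-ethoxyvinyl one); [2+2] cycloaddition with 4 gives 7, a second four-electron opening gives 8, and thermal disrotatory six-electron electrocyclisation of 8 closes ring A as 9, which tautomerises to 10. The [2+2] step forms C8a–C8 and C7–C6 and the electrocyclisation forms C8a–C4a (flavone numbering). No stereocentre is created: the one in 7 is lost on ring opening, and the E geometry of 8 needed for closure is accessible because the opening of 7 is reversible. The selectivity needed is the orientation of the [2+2] step, secured by the polarisation of 4: its carbon remote from oxygen, the one bearing the prenyl CH2, is the nucleophilic end and bonds to the ketene carbonyl carbon, so the former ketene oxygen becomes the one free hydroxyl beside the prenyl group, with the silyl ether on the other side and the ethyl ether meta. The isolated trisubstituted alkene is a far weaker ketene partner than the ynol ether and is untouched by neutral heat, the bulky silyl group suppresses oxygen-to-carbon silyl shift in 4, and the small excess of 4 keeps 6 from acylating the product phenol.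

Step 3
Reactants: 10 5-ethoxy-2-(3-methylbut-2-en-1-yl)-3-[(triisopropylsilyl)oxy]phenol
Product: 12 6-ethoxy-2-hydroxy-3-(3-methylbut-2-en-1-yl)-4-[(triisopropylsilyl)oxy]benzaldehyde, via hydroxymethylphenol 11 (not isolated)
Conditions: MgCl2, Et3N, (CH2O)n, MeCN, 80 °C; dilute aq. HCl work-up at 0 °C
Reagents that add atoms: paraformaldehyde (source of formaldehyde), C=O
Why: Magnesium-mediated ortho-formylation (Casnati–Skattebøl): the magnesium phenoxide of 10 delivers formaldehyde through a six-membered chelate to the only free ortho carbon to give 11, which a second formaldehyde oxidises by hydride transfer. The chelate keeps the reaction away from the para carbon, and the basic medium leaves the prenyl group and the silyl ether alone.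

Step 4
Reactants: 13 3,5-dibromo-4-hydroxybenzaldehyde
Product: 15 4-hydroxy-3,5-bis(3-methylbut-2-en-1-yl)benzaldehyde, via monoprenyl bromide 14 (not isolated)
Conditions: tributyl(3-methylbut-2-en-1-yl)stannane (2.6 equiv), Pd(PPh3)4 (cat.), DMF, 90 °C; aq. KF work-up
Reagents that add atoms: tributyl(3-methylbut-2-en-1-yl)stannane, CCCC[Sn](CCCC)(CCCC)CC=C(C)C
Why: Twofold Stille coupling: oxidative addition is eased by the para formyl group, and reductive elimination at the less hindered end of the allylpalladium unit should give the linear prenyl arene. The neutral stannane reacts with neither the free phenol nor the aldehyde in the absence of a Lewis acid.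

Step 5
Reactants: 15 4-hydroxy-3,5-bis(3-methylbut-2-en-1-yl)benzaldehyde
Product: 16 3,5-bis(3-methylbut-2-en-1-yl)-4-[(triisopropylsilyl)oxy]benzaldehyde
Conditions: triisopropylsilyl triflate, 2,6-lutidine, CH2Cl2, 0 → 25 °C
Reagents that add atoms: triisopropylsilyl trifluoromethanesulfonate, CC(C)[Si](OS(=O)(=O)C(F)(F)F)(C(C)C)C(C)C
Why: O-Silylation with a silyl triflate and a hindered pyridine base, which is reactive enough for a phenol flanked by two CH2 groups while the base keeps triflic acid away from the alkenes. The same silyl group as on O7 is chosen so that one fluoride step frees both hydroxyls at the end.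

Step 6
Reactants: 16 3,5-bis(3-methylbut-2-en-1-yl)-4-[(triisopropylsilyl)oxy]benzaldehyde
Product: 17 [4-ethynyl-2,6-bis(3-methylbut-2-en-1-yl)phenoxy]triisopropylsilane
Conditions: dimethyl (1-diazo-2-oxopropyl)phosphonate, K2CO3, MeOH–THF, 0 → 25 °C
Reagents that add atoms: dimethyl (1-diazo-2-oxopropyl)phosphonate, COP(=O)(OC)C(=[N+]=[N-])C(C)=O
Why: Seyferth–Gilbert homologation in the Ohira–Bestmann form: methanolysis of the reagent gives the diazomethylphosphonate anion, which olefinates the aldehyde and, after loss of N2 and 1,2-hydrogen shift, leaves the terminal alkyne. The doubly ortho-substituted triisopropylsilyl ether is expected to resist K2CO3 in methanol at room temperature.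

Step 7
Reactants: 17 [4-ethynyl-2,6-bis(3-methylbut-2-en-1-yl)phenoxy]triisopropylsilane; 12 6-ethoxy-2-hydroxy-3-(3-methylbut-2-en-1-yl)-4-[(triisopropylsilyl)oxy]benzaldehyde
Product: 19 racemic 3-ethoxy-2-(1-hydroxy-3-{3,5-bis(3-methylbut-2-en-1-yl)-4-[(triisopropylsilyl)oxy]phenyl}prop-2-yn-1-yl)-6-(3-methylbut-2-en-1-yl)-5-[(triisopropylsilyl)oxy]phenol, via lithium acetylide 18 (not isolated)
Conditions: 17 (2.3 equiv), n-BuLi (2.2 equiv), THF, −78 °C; then 12, −78 → 0 °C; aq. NH4Cl
Reagents that add atoms: none
Why: 1,2-Addition of a lithium acetylide to an aldehyde: the first equivalent of 18 deprotonates the phenol of 12 (returning 17, which is recovered) and the second adds to the lithium phenoxide aldehyde, the usual way to handle unprotected salicylaldehydes. The new carbinol centre forms as a racemate and is removed in step 8.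

Step 8
Reactants: 19 racemic 3-ethoxy-2-(1-hydroxy-3-{3,5-bis(3-methylbut-2-en-1-yl)-4-[(triisopropylsilyl)oxy]phenyl}prop-2-yn-1-yl)-6-(3-methylbut-2-en-1-yl)-5-[(triisopropylsilyl)oxy]phenol
Product: 20 1-[6-ethoxy-2-hydroxy-3-(3-methylbut-2-en-1-yl)-4-[(triisopropylsilyl)oxy]phenyl]-3-{3,5-bis(3-methylbut-2-en-1-yl)-4-[(triisopropylsilyl)oxy]phenyl}prop-2-yn-1-one
Conditions: activated MnO2 (excess), CH2Cl2, 25 °C
Reagents that add atoms: none
Why: MnO2 oxidation of an alcohol that is both benzylic and propargylic to the ynone. The reagent is selective for such activated alcohols and should leave the phenol, the isolated alkenes and the silyl ethers untouched.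

Step 9
Reactants: 20 1-[6-ethoxy-2-hydroxy-3-(3-methylbut-2-en-1-yl)-4-[(triisopropylsilyl)oxy]phenyl]-3-{3,5-bis(3-methylbut-2-en-1-yl)-4-[(triisopropylsilyl)oxy]phenyl}prop-2-yn-1-one
Product: 22 5-ethoxy-8-(3-methylbut-2-en-1-yl)-2-{3,5-bis(3-methylbut-2-en-1-yl)-4-[(triisopropylsilyl)oxy]phenyl}-7-[(triisopropylsilyl)oxy]-4H-chromen-4-one, via enaminone 21 (not isolated)
Conditions: Et2NH, EtOH, 25 → 60 °C
Reagents that add atoms: none
Why: Amine-relayed cyclisation of an o-hydroxyaryl ynone: conjugate addition of Et2NH gives 21, the phenol adds to the same β-carbon and the amine is expelled, so only the six-membered pyranone can form and the five-membered aurone is excluded. Only the oxygen on C8a is free to close the ring, because O5 is held as its ethyl ether.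

Step 10
Reactants: 22 5-ethoxy-8-(3-methylbut-2-en-1-yl)-2-{3,5-bis(3-methylbut-2-en-1-yl)-4-[(triisopropylsilyl)oxy]phenyl}-7-[(triisopropylsilyl)oxy]-4H-chromen-4-one
Product: 23 5-hydroxy-8-(3-methylbut-2-en-1-yl)-2-{3,5-bis(3-methylbut-2-en-1-yl)-4-[(triisopropylsilyl)oxy]phenyl}-7-[(triisopropylsilyl)oxy]-4H-chromen-4-one
Conditions: MgI2·OEt2 (excess), toluene, 80 °C; aq. NH4Cl, Na2S2O3
Reagents that add atoms: none
Why: Chelation-directed dealkylation: divalent magnesium bridges the C4 carbonyl and the O5 ether oxygen and iodide removes the ethyl group by SN2 attack, while the two silyl ethers, which are not next to the carbonyl, are not activated. Because every hydroxyl flanking a prenyl group is still silylated, no phenol is free to add to an alkene and no HI is generated from free phenols.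

Step 11
Reactants: 23 5-hydroxy-8-(3-methylbut-2-en-1-yl)-2-{3,5-bis(3-methylbut-2-en-1-yl)-4-[(triisopropylsilyl)oxy]phenyl}-7-[(triisopropylsilyl)oxy]-4H-chromen-4-one
Product: 24 Epimedonin L, 5,7-dihydroxy-2-[4-hydroxy-3,5-bis(3-methylbut-2-en-1-yl)phenyl]-8-(3-methylbut-2-en-1-yl)-4H-chromen-4-one
Conditions: TBAF, AcOH, THF, 0 → 25 °C
Reagents that add atoms: none
Why: Fluoride cleavage of both aryl silyl ethers in one operation. Acetic acid buffers the phenoxides so that the electron-rich triphenol is not exposed to base and air, and no acid strong enough to cyclise a prenyl group onto a neighbouring hydroxyl is present.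

Compound list

1 | ethyl 4-methylpent-3-enoate | CCOC(=O)CC=C(C)C | starting material
2 | lithium 1,1-dibromo-5-methylhexa-1,4-dien-2-olate (not isolated) | [Li+].[O-]C(CC=C(C)C)=C(Br)Br | intermediate
3 | lithium 5-methylhex-4-en-1-yn-1-olate (not isolated) | [Li+].[O-]C#CCC=C(C)C | intermediate
4 | triisopropyl[(5-methylhex-4-en-1-yn-1-yl)oxy]silane | CC(C)=CCC#CO[Si](C(C)C)(C(C)C)C(C)C | intermediate
5 | 3-ethoxycyclobut-2-en-1-one | CCOC1=CC(=O)C1 | starting material
6 | 3-ethoxybuta-1,3-dien-1-one (not isolated) | C=C(OCC)C=C=O | intermediate
7 | racemic 4-(1-ethoxyethenyl)-2-(3-methylbut-2-en-1-yl)-3-[(triisopropylsilyl)oxy]cyclobut-2-en-1-one (not isolated) | CCOC(=C)C1C(=O)C(CC=C(C)C)=C1O[Si](C(C)C)(C(C)C)C(C)C | intermediate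
8 | (3E)-5-ethoxy-2-(3-methylbut-2-en-1-yl)-3-[(triisopropylsilyl)oxy]hexa-1,3,5-trien-1-one (not isolated) | C=C(OCC)/C=C(O[Si](C(C)C)(C(C)C)C(C)C)\C(CC=C(C)C)=C=O | intermediate
9 | 5-ethoxy-2-(3-methylbut-2-en-1-yl)-3-[(triisopropylsilyl)oxy]cyclohexa-2,4-dien-1-one (not isolated) | CCOC1=CC(O[Si](C(C)C)(C(C)C)C(C)C)=C(CC=C(C)C)C(=O)C1 | intermediate
10 | 5-ethoxy-2-(3-methylbut-2-en-1-yl)-3-[(triisopropylsilyl)oxy]phenol | CCOc1cc(O)c(CC=C(C)C)c(O[Si](C(C)C)(C(C)C)C(C)C)c1 | intermediate
11 | 3-ethoxy-2-(hydroxymethyl)-6-(3-methylbut-2-en-1-yl)-5-[(triisopropylsilyl)oxy]phenol (present as its magnesium salt, not isolated) | CCOc1cc(O[Si](C(C)C)(C(C)C)C(C)C)c(CC=C(C)C)c(O)c1CO | intermediate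
12 | 6-ethoxy-2-hydroxy-3-(3-methylbut-2-en-1-yl)-4-[(triisopropylsilyl)oxy]benzaldehyde | CCOc1cc(O[Si](C(C)C)(C(C)C)C(C)C)c(CC=C(C)C)c(O)c1C=O | intermediate
13 | 3,5-dibromo-4-hydroxybenzaldehyde | O=Cc1cc(Br)c(O)c(Br)c1 | starting material
14 | 3-bromo-4-hydroxy-5-(3-methylbut-2-en-1-yl)benzaldehyde (not isolated) | O=Cc1cc(Br)c(O)c(CC=C(C)C)c1 | intermediate
15 | 4-hydroxy-3,5-bis(3-methylbut-2-en-1-yl)benzaldehyde | O=Cc1cc(CC=C(C)C)c(O)c(CC=C(C)C)c1 | intermediate
16 | 3,5-bis(3-methylbut-2-en-1-yl)-4-[(triisopropylsilyl)oxy]benzaldehyde | O=Cc1cc(CC=C(C)C)c(O[Si](C(C)C)(C(C)C)C(C)C)c(CC=C(C)C)c1 | intermediate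
17 | [4-ethynyl-2,6-bis(3-methylbut-2-en-1-yl)phenoxy]triisopropylsilane | C#Cc1cc(CC=C(C)C)c(O[Si](C(C)C)(C(C)C)C(C)C)c(CC=C(C)C)c1 | intermediate
18 | ({3,5-bis(3-methylbut-2-en-1-yl)-4-[(triisopropylsilyl)oxy]phenyl}ethynyl)lithium (not isolated) | [Li]C#Cc1cc(CC=C(C)C)c(O[Si](C(C)C)(C(C)C)C(C)C)c(CC=C(C)C)c1 | intermediate
19 | racemic 3-ethoxy-2-(1-hydroxy-3-{3,5-bis(3-methylbut-2-en-1-yl)-4-[(triisopropylsilyl)oxy]phenyl}prop-2-yn-1-yl)-6-(3-methylbut-2-en-1-yl)-5-[(triisopropylsilyl)oxy]phenol | CCOc1cc(O[Si](C(C)C)(C(C)C)C(C)C)c(CC=C(C)C)c(O)c1C(O)C#Cc1cc(CC=C(C)C)c(O[Si](C(C)C)(C(C)C)C(C)C)c(CC=C(C)C)c1 | intermediate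
20 | 1-[6-ethoxy-2-hydroxy-3-(3-methylbut-2-en-1-yl)-4-[(triisopropylsilyl)oxy]phenyl]-3-{3,5-bis(3-methylbut-2-en-1-yl)-4-[(triisopropylsilyl)oxy]phenyl}prop-2-yn-1-one | CCOc1cc(O[Si](C(C)C)(C(C)C)C(C)C)c(CC=C(C)C)c(O)c1C(=O)C#Cc1cc(CC=C(C)C)c(O[Si](C(C)C)(C(C)C)C(C)C)c(CC=C(C)C)c1 | intermediate
21 | 3-(diethylamino)-1-[6-ethoxy-2-hydroxy-3-(3-methylbut-2-en-1-yl)-4-[(triisopropylsilyl)oxy]phenyl]-3-{3,5-bis(3-methylbut-2-en-1-yl)-4-[(triisopropylsilyl)oxy]phenyl}prop-2-en-1-one (mixture of E and Z isomers, not isolated) | CCOc1cc(O[Si](C(C)C)(C(C)C)C(C)C)c(CC=C(C)C)c(O)c1C(=O)C=C(N(CC)CC)c1cc(CC=C(C)C)c(O[Si](C(C)C)(C(C)C)C(C)C)c(CC=C(C)C)c1 | intermediate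
22 | 5-ethoxy-8-(3-methylbut-2-en-1-yl)-2-{3,5-bis(3-methylbut-2-en-1-yl)-4-[(triisopropylsilyl)oxy]phenyl}-7-[(triisopropylsilyl)oxy]-4H-chromen-4-one | CCOc1cc(O[Si](C(C)C)(C(C)C)C(C)C)c(CC=C(C)C)c2oc(-c3cc(CC=C(C)C)c(O[Si](C(C)C)(C(C)C)C(C)C)c(CC=C(C)C)c3)cc(=O)c12 | intermediate
23 | 5-hydroxy-8-(3-methylbut-2-en-1-yl)-2-{3,5-bis(3-methylbut-2-en-1-yl)-4-[(triisopropylsilyl)oxy]phenyl}-7-[(triisopropylsilyl)oxy]-4H-chromen-4-one | Oc1cc(O[Si](C(C)C)(C(C)C)C(C)C)c(CC=C(C)C)c2oc(-c3cc(CC=C(C)C)c(O[Si](C(C)C)(C(C)C)C(C)C)c(CC=C(C)C)c3)cc(=O)c12 | intermediate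
24 | Epimedonin L, 5,7-dihydroxy-2-[4-hydroxy-3,5-bis(3-methylbut-2-en-1-yl)phenyl]-8-(3-methylbut-2-en-1-yl)-4H-chromen-4-one (no stereocentre) | CC(C)=CCc1cc(-c2cc(=O)c3c(O)cc(O)c(CC=C(C)C)c3o2)cc(CC=C(C)C)c1O | target

Total step count: 11. Longest linear sequence: 8 steps (steps 1, 2, 3, 7, 8, 9, 10, 11 from 1; the ring B branch through steps 4, 5, 6 and then 7 to 11 is equally long).

Least certain steps

Step 2 (key step). The vinylogous-ester stabilisation of 5 may make its ring opening slow, so that long heating lets the ketene oligomerise, acylate the newly formed phenol, or outlast the ynol ether, which can rearrange by silyl shift. The orientation of the cycloaddition is not the concern; the rate balance is. Fallback, setting out from 4 and returning at 10: the same ketene is generated below room temperature by dehydrochlorination instead of electrocyclic opening. Commercial ethyl (2E)-3-ethoxybut-2-enoate is saponified to (2E)-3-ethoxybut-2-enoic acid F1, which oxalyl chloride converts into (2E)-3-ethoxybut-2-enoyl chloride F2. Slow addition of triethylamine to F2 and 4 in CH2Cl2 at 0 to 25 °C gives 6 by 1,4-elimination, and 6 is trapped at once as 7. Brief heating of 7 in toluene then carries it through 8 and 9 to 10. The generation of vinylketenes from unsaturated acid chlorides and their addition to siloxyalkynes is known chemistry, and it separates the ketene-forming event from the thermal electrocyclic steps.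

Step 10. SN2 attack of iodide at an ethyl carbon is slower than at a methyl or benzyl carbon. Forcing the reaction may cause loss of silyl groups and then acid-mediated addition of a freed hydroxyl or of HI to a prenyl alkene. Fallback, setting out from 22 and returning at 24: the protecting groups and the dealkylation mechanism are both changed. 22 is desilylated with buffered TBAF to the 5-O-ethyl diol F6. Acetic anhydride, pyridine and DMAP give the 7,4′-diacetate F7. BCl3 in CH2Cl2 at −78 °C, quenched cold into aqueous NaHCO3, cleaves the peri ethyl ether through a boron chelate that delivers chloride internally, a method that works for ethyl ethers, and gives the 5-hydroxy diacetate F8. The acetates are inert to BCl3 at this temperature and keep the oxygens beside the prenyl groups non-nucleophilic. K2CO3 in methanol under argon then removes both acetates to give 24.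

Step 7. The lithium phenoxide formed from 12 makes the aldehyde a vinylogous carboxylate, and two further oxygen donors lower its electrophilicity again. Addition may therefore stall, and warming to drive it invites silyl transfer or decomposition of the acetylide. Fallback, setting out from 12 and returning at 22: the phenol is masked so that the aldehyde is a normal electrophile. Allyl bromide and K2CO3 in DMF at 25 °C give the O-allyl aldehyde F3. Addition of 18 (1.2 equiv) gives the propargylic alcohol F4, and MnO2 gives the O-allyl ynone F5. Pd(PPh3)4 (zerovalent palladium, catalytic) with Et2NH in THF–EtOH removes the allyl group under neutral conditions to give 20, which under the same amine passes through 21 to 22. This costs one step more than the main route and avoids any acid.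

Step 4. Allyl transfer from tin can lose regiochemical integrity (bond formation at the more substituted allyl terminus), palladium hydride can move the double bond into conjugation with the ring, and the second coupling next to a free hydroxyl may stop short. Fallback, setting out from 13 and returning at 15: the prenyl groups are built in two stages, so that no unsymmetrical allyl unit is transferred. Tributyl(prop-2-en-1-yl)stannane and Pd(PPh3)4 in DMF convert 13 through the mono-allyl bromide F9 into the diallyl aldehyde F10. Cross-metathesis with excess 2-methylbut-2-ene and the second-generation Grubbs catalyst in CH2Cl2 at 40 °C then exchanges each terminal CH2 for an isopropylidene unit, through the mixed allyl prenyl aldehyde F11, to give 15.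

Further compounds

F1 | step 2 | (2E)-3-ethoxybut-2-enoic acid | CCO/C(C)=C/C(=O)O
F2 | step 2 | (2E)-3-ethoxybut-2-enoyl chloride | CCO/C(C)=C/C(=O)Cl
F3 | step 7 | 6-ethoxy-3-(3-methylbut-2-en-1-yl)-2-(prop-2-en-1-yloxy)-4-[(triisopropylsilyl)oxy]benzaldehyde | CCOc1cc(O[Si](C(C)C)(C(C)C)C(C)C)c(CC=C(C)C)c(OCC=C)c1C=O
F4 | step 7 | racemic 1-[6-ethoxy-3-(3-methylbut-2-en-1-yl)-2-(prop-2-en-1-yloxy)-4-[(triisopropylsilyl)oxy]phenyl]-3-{3,5-bis(3-methylbut-2-en-1-yl)-4-[(triisopropylsilyl)oxy]phenyl}prop-2-yn-1-ol | CCOc1cc(O[Si](C(C)C)(C(C)C)C(C)C)c(CC=C(C)C)c(OCC=C)c1C(O)C#Cc1cc(CC=C(C)C)c(O[Si](C(C)C)(C(C)C)C(C)C)c(CC=C(C)C)c1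
F5 | step 7 | 1-[6-ethoxy-3-(3-methylbut-2-en-1-yl)-2-(prop-2-en-1-yloxy)-4-[(triisopropylsilyl)oxy]phenyl]-3-{3,5-bis(3-methylbut-2-en-1-yl)-4-[(triisopropylsilyl)oxy]phenyl}prop-2-yn-1-one | CCOc1cc(O[Si](C(C)C)(C(C)C)C(C)C)c(CC=C(C)C)c(OCC=C)c1C(=O)C#Cc1cc(CC=C(C)C)c(O[Si](C(C)C)(C(C)C)C(C)C)c(CC=C(C)C)c1
F6 | step 10 | 5-ethoxy-7-hydroxy-2-[4-hydroxy-3,5-bis(3-methylbut-2-en-1-yl)phenyl]-8-(3-methylbut-2-en-1-yl)-4H-chromen-4-one | CCOc1cc(O)c(CC=C(C)C)c2oc(-c3cc(CC=C(C)C)c(O)c(CC=C(C)C)c3)cc(=O)c12
F7 | step 10 | 4-[7-acetoxy-5-ethoxy-8-(3-methylbut-2-en-1-yl)-4-oxo-4H-chromen-2-yl]-2,6-bis(3-methylbut-2-en-1-yl)phenyl acetate | CCOc1cc(OC(C)=O)c(CC=C(C)C)c2oc(-c3cc(CC=C(C)C)c(OC(C)=O)c(CC=C(C)C)c3)cc(=O)c12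
F8 | step 10 | 4-[7-acetoxy-5-hydroxy-8-(3-methylbut-2-en-1-yl)-4-oxo-4H-chromen-2-yl]-2,6-bis(3-methylbut-2-en-1-yl)phenyl acetate | Oc1cc(OC(C)=O)c(CC=C(C)C)c2oc(-c3cc(CC=C(C)C)c(OC(C)=O)c(CC=C(C)C)c3)cc(=O)c12
F9 | step 4 | 3-bromo-4-hydroxy-5-(prop-2-en-1-yl)benzaldehyde | O=Cc1cc(Br)c(O)c(CC=C)c1
F10 | step 4 | 4-hydroxy-3,5-di(prop-2-en-1-yl)benzaldehyde | O=Cc1cc(CC=C)c(O)c(CC=C)c1
F11 | step 4 | 4-hydroxy-3-(3-methylbut-2-en-1-yl)-5-(prop-2-en-1-yl)benzaldehyde | O=Cc1cc(CC=C)c(O)c(CC=C(C)C)c1
A1 | alternative 1 | ethyl 4-oxocyclohexane-1-carboxylate | CCOC(=O)C1CCC(=O)CC1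
A2 | alternative 1 | 1-bromo-3-methylbut-2-ene | CC(C)=CCBr
A3 | alternative 1 | ethyl 3,5-bis(3-methylbut-2-en-1-yl)-4-oxocyclohexane-1-carboxylate (all-cis meso isomer drawn; any diastereomer serves) | CCOC(=O)[C@H]1C[C@@H](CC=C(C)C)C(=O)[C@@H](CC=C(C)C)C1
A4 | alternative 1 | ethyl 4-hydroxy-3,5-bis(3-methylbut-2-en-1-yl)benzoate | CCOC(=O)c1cc(CC=C(C)C)c(O)c(CC=C(C)C)c1
A5 | alternative 2 | 4-[5,7-diacetoxy-4-oxo-8-(prop-2-en-1-yl)-4H-chromen-2-yl]-2,6-di(prop-2-en-1-yl)phenyl acetate | CC(=O)Oc1cc(OC(C)=O)c2c(=O)cc(-c3cc(CC=C)c(OC(C)=O)c(CC=C)c3)oc2c1CC=C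
A6 | alternative 2 | 2-methylbut-2-ene | CC=C(C)C
A7 | alternative 2 | Epimedonin L triacetate | CC(=O)Oc1cc(OC(C)=O)c2c(=O)cc(-c3cc(CC=C(C)C)c(OC(C)=O)c(CC=C(C)C)c3)oc2c1CC=C(C)C
A8 | alternative 3 | racemic methyl 6-[4-(methoxymethoxy)-3,5-bis(3-methylbut-2-en-1-yl)phenyl]-2-(6-methyl-2-oxohept-5-en-3-yl)-4-oxo-4H-pyran-3-carboxylate | COC(=O)c1c(C(CC=C(C)C)C(C)=O)oc(-c2cc(CC=C(C)C)c(OCOC)c(CC=C(C)C)c2)cc1=O
A9 | alternative 3 | Epimedonin L 4′-methoxymethyl ether | COCOc1c(CC=C(C)C)cc(-c2cc(=O)c3c(O)cc(O)c(CC=C(C)C)c3o2)cc1CC=C(C)C
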